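Amounts first: these flasks differ in how much X and how much Q they hold, and the question is what that does to the selectivity, the share of J in J plus Z.

| flask | X | Q | remark | time |
|---|---|---|---|---|
| ochre | 20 mM | 0.62 µM | run made earlier |  |
| blue | 20 mM | 4.7 µM | run made earlier |  |
| red | 21 mM | 4 µM | run made earlier |  |
| Saturday's | 30 mM | 1.2 µM |  | 8.0 min |
| Sunday's | 60 mM | 6.0 µM |  | 8.0 min |
| Thursday's | 20 mM | 4.0 µM |  | 8.0 min |
| Friday's | 12 mM | 2.5 µM |  | 8.0 min |

| run | time / min | J / % | Z / % |
|---|---|---|---|
| ochre | 0.333 | 0 | 0.2 |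
| ochre | 0.500 | 2.0 | 0.2 |
| ochre | 0.833 | 1.5 | 0 |
| ochre | 1.33 | 2.7 | 0 |
| ochre | 2.50 | 4.6 | 0 |
| ochre | 4.00 | 7.4 | 0 |
| blue | 0.333 | 3.7 | 0 |
| blue | 0.500 | 6.9 | 0 |
| blue | 0.833 | 10.9 | 0.7 |
| blue | 1.33 | 17.4 | 1.1 |
| blue | 2.50 | 30.2 | 2.6 |
| blue | 4.00 | 46.2 | 7.9 |
| red | 0.333 | 4.1 | 0.2 |
| red | 0.667 | 7.4 | 1.2 |
| red | 1.00 | 10.9 | 0.7 |
| red | 2.00 | 21.1 | 1.5 |
| red | 4.00 | 38.4 | 5.5 |

(readings scatter by 0.5 percentage points)

- the share counts what is present at the end, not what went on to other products

* the flasks put in order of share of J in all that became J or Z, best first, at 8.0 min (Saturday's / Sunday's / Thursday's / Friday's)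
* the share of J in all that became J or Z of the flask you put first, at 8.0 min
* the share of J in all that became J or Z of the flask you put last, at 8.0 min

The share is 1/(1 + [Z]/[J]), so the argument at the board is about the ratio [Z]/[J]. Two people read the runs differently, and both take the speed from the blue run: at 4.00 min it has converted 54.1 % of its X, a turnover number of about 576 min⁻¹.

The conversion side says the ratio follows the fraction of X converted. Blue's ratio of 0.171 makes it 0.316 times that fraction. Friday's, reckoned at 95.9 % converted, then gets a share of 76.7 %, and Sunday's, reckoned at 46.0 %, gets 87.3 %.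

The dose side says the ratio follows the dose D = [Q]t, and I reckon with this side. Its yardstick is the dose divided by the ratio: blue gives 110 µM·min and red gives 112 µM·min, both readings with Z good to 0.5 percentage points. In logarithms, the log of the ratio is log D minus the log of the yardstick, so a decade of dose is a decade of ratio. The logs of D over the yardstick are −1.06 for Saturday's, −0.740 for Friday's, −0.536 for Thursday's and −0.360 for Sunday's. My shares, in the same order of flasks, are then 92.0 %, 84.6 %, 77.5 % and 69.6 %.

In the three runs, charged with 20 mM or 21 mM of X, conversion and dose rise together, so among these runs the conversion side reads as well as the dose side. Sunday's, charged with 60 mM, and Friday's, charged with 12 mM, are where they part.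

The forecast stands with the dose side: Saturday's > Friday's > Thursday's > Sunday's, 92 % and 68 %, the last below my figure, and it calls the step to Z “also Q-catalysed and first order in J”.

The simulation gives Saturday's > Friday's > Thursday's > Sunday's, with 91.4 %, 83.6 %, 79.0 % and 75.7 %, which is 7.7 points above the forecast's low.

    X + Q → J + Q, rate k1*[X]*[Q]/(1 + ([X]/Km1) + ([X]/Ksi1)^2) (7.40 mM, 15.0 mM, k = 1.60 × 10⁵ M⁻¹ min⁻¹)
    J + Q ⇌ Z + Q, rate k2*[Q]*[J] forward; the back reaction follows from the equilibrium constant (K = 0.650, k = 22000 M⁻¹ min⁻¹)
    Q + J → L (k = 3.90 M⁻¹ min⁻¹)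

The order is the dose's. At 8.00 min Saturday's ratio is 0.0946 against the yardstick's 0.0873, but Sunday's is 0.320, lower than the yardstick's 0.437. The neighbour of Saturday's charged with 0.0048 mM of Q has a dose of 38.4 µM·min, between Thursday's 32.0 µM·min and Sunday's 48.0 µM·min, so the yardstick gives it a ratio of 0.349 and a share of 74.1 %. That neighbour ends with J at 52.4 % and Z at 14.7 %, a share of 78.1 %.

The earlier runs and the new flask stem from a simulated flask with made-up constants, and the scatter is random.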